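| setting | teal | ochre | violet | flask |
|---|---|---|---|---|
| substrate | 0.10 M | 0.10 M | 0.10 M | 0.10 M |
| first nucleophile | 2 equiv | 2 equiv | 2 equiv | 2.00 equiv |
| second nucleophile | 1.1 equiv | 1.1 equiv | 2.2 equiv | 1.10 equiv |
| capture agent | 0.015 M | 0.060 M | 0.030 M | 0.0300 M |
| remark | run made earlier | run made earlier | run made earlier |  |
| time |  |  |  | 2.0 min |

| run | time / s | target / % | other capture product / % |
|---|---|---|---|
| teal | 10.0 | 4.0 | 4.8 |
| teal | 20.0 | 7.7 | 10.2 |
| teal | 30.0 | 11.0 | 13.2 |
| teal | 50.0 | 15.6 | 20.3 |
| teal | 80.0 | 22.0 | 27.8 |
| teal | 90.0 | 24.4 | 30.1 |
| ochre | 10.0 | 4.5 | 5.5 |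
| ochre | 12.0 | 4.7 | 6.1 |
| ochre | 20.0 | 7.8 | 9.6 |
| ochre | 40.0 | 14.1 | 16.9 |
| ochre | 60.0 | 18.9 | 22.6 |
| ochre | 90.0 | 24.6 | 30.2 |
| violet | 10.0 | 2.9 | 7.2 |
| violet | 25.0 | 6.9 | 15.5 |
| violet | 40.0 | 9.7 | 22.2 |
| violet | 60.0 | 12.6 | 31.2 |
| violet | 90.0 | 14.9 | 39.3 |

(each reading ± 0.5 percentage points)

1. ratio of target to other capture product at 1.5 s
2. ratio of target to other capture product at 15 s
3. ratio of target to other capture product at 2.0 min

- steps under discussion: substrate -> open intermediate; first nucleophile + open intermediate -> target; second nucleophile + open intermediate -> other capture product; target -> over-reaction product; open intermediate + capture agent -> trapped intermediate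

0.457 are the odds, as read from the early readings, that a molecule of open intermediate takes first nucleophile rather than second nucleophile at equal concentrations of the two: the fork factor, or selectivity factor. Target and other capture product are the two exits of that fork, so an early ratio of the two products equals the fork factor times c(first nucleophile)/c(second nucleophile).

The fork factor can be read in two ways. Teal and ochre can be pooled: with capture agent at 0.015 M and 0.060 M, target reads 24.4% and 24.6% at 90.0 s. Their readings up to 20.0 s, scaled by the charges, give 0.439. Violet, with 2.2 equiv of second nucleophile, gives 0.475 up to 25.0 s. A scatter of 0.5 percentage points on violet's target readings of 2.9% and 6.9% covers that gap, so the mean is trusted.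

At 90.0 s the ways part: teal gives 0.446, violet 0.417. The late reading is the one that cheats. In violet, other capture product at 39.3% stands above target at 14.9%, so more second nucleophile than first nucleophile has been spent and the fork should tilt towards target, yet the ratio sinks. That points to target leaving, so the late ratio is no measure of the fork.

For the flask, the fork factor and the charges give 0.830 at 1.5 s and 15 s, and somewhat less at 2.0 min. The forecast says 0.82, 0.81 and 0.8, holding that “These effects nearly cancel”.

The flask gives 0.856, 0.854 and 0.787.

    substrate → open intermediate (k = 0.00958 /s)
    first nucleophile + open intermediate → target (k = 7.63 /M/s)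
    second nucleophile + open intermediate → other capture product (k = 16.2 /M/s)
    target → over-reaction product (k = 0.00265 /s)
    open intermediate + capture agent → trapped intermediate (k = 0.0276 /M/s)

The early ratios stand close to the reckoned 0.830. The hour of the reading is the largest single effect on the late ratio: at 20.0 min the flask stands at 0.0579, not 0.787. The fall by 2.0 min comes in part from the step from target to over-reaction product: that step has taken 5.50% of the substrate charged, and the same flask without it ends at 0.943. For a neighbour flask charged with 1.90 equiv of second nucleophile, the fork factor gives 0.481 at 1.5 s; the computed ratio is 0.495.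

The earlier runs and the new flask were computed with made-up constants.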